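**Retrosynthetic overview**
- The target comes from hydrogenolysis of its 3'-O-benzyl ether, and that flavone from I2/DMSO closure and dehydrogenation of ring C (O1–C2 bond) of a 2',6'-dihydroxy-4'-methoxychalcone.
- Key disconnection, the C4a–C5 bond of ring A: the chalcone arises when methoxide opens a 6-(cinnamoylmethyl)-4-methoxy-2-pyrone and the masked triketide folds onto its own ester by Claisen condensation.
- The pyrone precursor is cut at C4–C4a: the 6-methyl anion of 4-methoxy-6-methyl-2-pyrone is acylated with a cinnamoyl Weinreb amide, made by Horner–Wadsworth–Emmons olefination of 3-benzyloxy-2,4,5-trimethoxybenzaldehyde (from 2,4,5-trimethoxybenzaldehyde by C3 lithiation–oxygenation).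
- Feature used: ring A carries oxygen on C5, C7 and C8a in a 1,3,5 pattern with the acyl carbon C4 on C4a, and only O7 is methylated, so the C5 and C8a oxygens are interchangeable until ring C closes.
- Ring order: ring B is bought, ring A is formed in step 6, ring C in step 7.

Key step: step 6

Remark: the opened pyrone keeps its ring alkene with the ester cis to the keto chain, which is the 2E descriptor by the CIP rules; under base the chalcone may equilibrate with its racemic flavanone isomer, which the ring C oxidation converts equally.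

**Step 1**
Reactants: 1 2,4,5-trimethoxybenzaldehyde
Product: 2 2-(2,4,5-trimethoxyphenyl)-1,3-dioxolane
Conditions: ethylene glycol, TsOH (cat.), toluene, reflux, Dean–Stark
Reagents that add atoms: ethylene glycol, OCCO
Why: Acid-catalysed acetalisation, driven by azeotropic removal of water, masks the aldehyde against the organolithium of the next step.

**Step 2**
Reactants: 2 2-(2,4,5-trimethoxyphenyl)-1,3-dioxolane
Product: 6 3-hydroxy-2,4,5-trimethoxybenzaldehyde, via aryllithium 3 (not isolated), via arylboronate 4 (not isolated), via phenol acetal 5 (not isolated)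
Conditions: n-BuLi, TMEDA, THF, −20 to 0 °C; B(OMe)3, −78 °C to rt; 30% H2O2, aq NaOH, 0 °C; Na2SO3; then 1 M HCl, THF, rt
Reagents that add atoms: hydrogen peroxide, OO; water, O
Why: Directed ortho-metalation should take place at C3–H, which is flanked by the 2- and 4-methoxy groups (the in-between site at which 1,2,4-trimethoxybenzene itself is lithiated) and is more acidic than C6–H with its single methoxy and weakly coordinating dioxolane neighbours, after which borylation, peroxide oxidation of the boronate by 1,2-aryl migration from boron to oxygen and, once excess peroxide is destroyed, acid hydrolysis of the acetal should give the phenol aldehyde.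

**Step 3**
Reactants: 6 3-hydroxy-2,4,5-trimethoxybenzaldehyde
Product: 7 3-benzyloxy-2,4,5-trimethoxybenzaldehyde
Conditions: BnBr, K2CO3, DMF, 60 °C
Reagents that add atoms: benzyl bromide, BrCc1ccccc1
Why: Williamson etherification of the phenoxide with benzyl bromide (SN2) installs a protecting group that withstands amide bases, Mg(OMe)2 and I2/DMSO and is removed at the end by hydrogenolysis.

**Step 4**
Reactants: 7 3-benzyloxy-2,4,5-trimethoxybenzaldehyde; 8 diethyl [2-(methoxy(methyl)amino)-2-oxoethyl]phosphonate
Product: 9 (E)-3-(3-benzyloxy-2,4,5-trimethoxyphenyl)-N-methoxy-N-methylprop-2-enamide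
Conditions: NaH, THF, 0 °C to rt
Reagents that add atoms: none
Why: Horner–Wadsworth–Emmons olefination with the amide-stabilised phosphonate anion should give the E alkene under thermodynamic control of the reversible addition and delivers the Weinreb amide acylating agent in one step.

**Step 5**
Reactants: 9 (E)-3-(3-benzyloxy-2,4,5-trimethoxyphenyl)-N-methoxy-N-methylprop-2-enamide; 10 4-methoxy-6-methyl-2H-pyran-2-one
Product: 12 6-[(E)-4-(3-benzyloxy-2,4,5-trimethoxyphenyl)-2-oxobut-3-enyl]-4-methoxy-2H-pyran-2-one, via lithiated pyrone 11 (not isolated)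
Conditions: 10 (1.5 equiv), LiN(iPr)2 (1.5 equiv), THF, −78 °C; then 9, −78 to −40 °C; cold 1 M HCl
Reagents that add atoms: none
Why: LiN(iPr)2 should remove a proton from the 6-methyl group of the pyrone to give the vinylogous enolate 11, which C-acylates the Weinreb amide in a crossed Claisen-type condensation; the chelated tetrahedral adduct persists until the acidic quench, so the more acidic product is never exposed to base and over-addition is avoided, and 1,2-addition should prevail because the electron-rich cinnamamide is a poor Michael acceptor.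

**Step 6**
Reactants: 12 6-[(E)-4-(3-benzyloxy-2,4,5-trimethoxyphenyl)-2-oxobut-3-enyl]-4-methoxy-2H-pyran-2-one
Product: 14 (E)-3-benzyloxy-2',6'-dihydroxy-2,4,5,4'-tetramethoxychalcone, via open-chain keto ester 13 (not isolated)
Conditions: Mg(OMe)2 (6 equiv), MeOH, reflux; then cold 1 M HCl
Reagents that add atoms: none
Why: Methoxide from Mg(OMe)2 adds to the lactone carbonyl of the pyrone and opens it to methyl ester 13, in which the former ring alkene holds the ester cis to the keto chain; the magnesium-chelated enolate of the methylene between the two ketones (C6 of 13, the future C4a) then attacks the ester carbonyl (C1 of 13, the future C5), methoxide leaves and enolisation aromatises ring A. The closest known reaction type is the base-mediated opening of 6-(2-oxoalkyl)-4-methoxy-2-pyrones and intramolecular Claisen recyclisation to acylphloroglucinol monomethyl ethers, the laboratory counterpart of the chalcone synthase folding. Ring A closes in a 6-exo-trig mode, the enolate carbon attacking an ester C=O that lies outside the new ring. No stereocentre is formed and the E alkene of the cinnamoyl unit is not touched. The selectivity needed is Claisen folding over aldol folding and over conjugate addition to the enone: the enol ether at the future C7 leaves no acidic methylene next to the ester for the aldol mode, oxa-Michael adducts and reclosure to the pyrone are reversible, and only the Claisen path ends in an irreversible aromatisation. Because the 4-methoxy group of the pyrone becomes the 7-methoxy group, the two phenols formed (from the lactone C=O and from the ring oxygen) are equivalent and no selective methylation is needed.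

**Step 7**
Reactants: 14 (E)-3-benzyloxy-2',6'-dihydroxy-2,4,5,4'-tetramethoxychalcone
Product: 16 3'-benzyloxy-5-hydroxy-7,2',4',5'-tetramethoxyflavone, via flavanone 15 (not isolated)
Conditions: I2 (10 mol%), DMSO, 120 °C
Reagents that add atoms: none
Why: Iodine-mediated oxidative cyclisation of a 2'-hydroxychalcone in DMSO: oxa-Michael closure of ring C through either of the two equivalent phenols gives flavanone 15 (its C2 stereocentre forms without control and is erased), iodination at C3 and loss of HI introduce the C2=C3 double bond, DMSO reoxidises the iodide, and the other phenol remains as the hydrogen-bonded 5-OH.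

**Step 8**
Reactants: 16 3'-benzyloxy-5-hydroxy-7,2',4',5'-tetramethoxyflavone
Product: 17 5,3'-dihydroxy-7,2',4',5'-tetramethoxyflavone
Conditions: H2 (1 atm), 10% Pd/C, EtOAc–MeOH, rt
Reagents that add atoms: none
Why: Palladium-catalysed hydrogenolysis of the benzyl aryl ether, stopped after one equivalent of hydrogen, should free the 3'-hydroxyl, since the C2=C3 bond of the flavone is part of a vinylogous ester in the pyranone ring and is reduced far more slowly under these mild conditions.

**Compound list**
1 | 2,4,5-trimethoxybenzaldehyde | COc1cc(OC)c(C=O)cc1OC | starting material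
2 | 2-(2,4,5-trimethoxyphenyl)-1,3-dioxolane | COc1cc(OC)c(C2OCCO2)cc1OC | intermediate
3 | [3-(1,3-dioxolan-2-yl)-2,5,6-trimethoxyphenyl]lithium | [Li]c1c(OC)c(C2OCCO2)cc(OC)c1OC | intermediate
4 | dimethyl [3-(1,3-dioxolan-2-yl)-2,5,6-trimethoxyphenyl]boronate | COc1cc(C2OCCO2)c(OC)c(B(OC)OC)c1OC | intermediate
5 | 2-(3-hydroxy-2,4,5-trimethoxyphenyl)-1,3-dioxolane | COc1cc(C2OCCO2)c(OC)c(O)c1OC | intermediate
6 | 3-hydroxy-2,4,5-trimethoxybenzaldehyde | COc1cc(C=O)c(OC)c(O)c1OC | intermediate
7 | 3-benzyloxy-2,4,5-trimethoxybenzaldehyde | COc1cc(C=O)c(OC)c(OCc2ccccc2)c1OC | intermediate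
8 | diethyl [2-(methoxy(methyl)amino)-2-oxoethyl]phosphonate | CCOP(=O)(CC(=O)N(C)OC)OCC | starting material
9 | (E)-3-(3-benzyloxy-2,4,5-trimethoxyphenyl)-N-methoxy-N-methylprop-2-enamide | CON(C)C(=O)/C=C/c1cc(OC)c(OC)c(OCc2ccccc2)c1OC | intermediate
10 | 4-methoxy-6-methyl-2H-pyran-2-one | COc1cc(C)oc(=O)c1 | starting material
11 | [(4-methoxy-2-oxo-2H-pyran-6-yl)methyl]lithium | [Li]Cc1cc(OC)cc(=O)o1 | intermediate
12 | 6-[(E)-4-(3-benzyloxy-2,4,5-trimethoxyphenyl)-2-oxobut-3-enyl]-4-methoxy-2H-pyran-2-one | COc1cc(CC(=O)/C=C/c2cc(OC)c(OC)c(OCc3ccccc3)c2OC)oc(=O)c1 | intermediate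
13 | methyl (2E,8E)-9-(3-benzyloxy-2,4,5-trimethoxyphenyl)-3-methoxy-5,7-dioxonona-2,8-dienoate | COC(=O)/C=C(/OC)CC(=O)CC(=O)/C=C/c1cc(OC)c(OC)c(OCc2ccccc2)c1OC | intermediate
14 | (E)-3-benzyloxy-2',6'-dihydroxy-2,4,5,4'-tetramethoxychalcone | COc1cc(O)c(C(=O)/C=C/c2cc(OC)c(OC)c(OCc3ccccc3)c2OC)c(O)c1 | intermediate
15 | (±)-2-(3-benzyloxy-2,4,5-trimethoxyphenyl)-5-hydroxy-7-methoxychroman-4-one (racemic) | COc1cc(O)c2c(c1)OC(CC2=O)c1cc(OC)c(OC)c(OCc3ccccc3)c1OC | intermediate
16 | 3'-benzyloxy-5-hydroxy-7,2',4',5'-tetramethoxyflavone | COc1cc(O)c2c(=O)cc(-c3cc(OC)c(OC)c(OCc4ccccc4)c3OC)oc2c1 | intermediate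
17 | 5,3'-dihydroxy-7,2',4',5'-tetramethoxyflavone | COc1cc(O)c2c(=O)cc(-c3cc(OC)c(OC)c(O)c3OC)oc2c1 | target

**Total step count:** 8
**Longest linear sequence:** 8 steps (1 to 17); compounds 8 and 10 are bought.

**Steps most likely to fail**

1. Step 6. The folding may go astray: the enolised pyrone may resist opening, methoxide or the chain enol oxygen may add to the enone, or aldol-type closure may compete, so that little Claisen product forms. The fallback sets out from aldehyde 7 and comes back at chalcone 14; it builds the chalcone by aldol condensation on a preformed ring A. Commercial 2',6'-dihydroxy-4'-methoxyacetophenone (CC(=O)c1c(O)cc(OC)cc1O) would be mono-protected with MOMCl and iPr2NEt in CH2Cl2 to 1-[2-hydroxy-4-methoxy-6-(methoxymethoxy)phenyl]ethanone F1. Claisen–Schmidt condensation of F1 with 7 (KOH, EtOH, rt) should give (E)-3-(3-benzyloxy-2,4,5-trimethoxyphenyl)-1-[2-hydroxy-4-methoxy-6-(methoxymethoxy)phenyl]prop-2-en-1-one F2. HCl in MeOH would then remove the MOM group to give 14.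

2. Step 5. The pyrone anion may add in conjugate fashion to the unsaturated amide, or metalation may occur at C3 of the pyrone instead of the methyl group, so that the C4–C4a bond is not formed cleanly. The fallback sets out from Weinreb amide 9 and comes back at pyrone 12; it replaces acylation by aldol addition and oxidation. iBu2AlH in THF at −78 °C would reduce 9 to (E)-3-(3-benzyloxy-2,4,5-trimethoxyphenyl)prop-2-enal F3. Lithiated pyrone 11 should add 1,2 to this aldehyde to give racemic 6-[(E)-4-(3-benzyloxy-2,4,5-trimethoxyphenyl)-2-hydroxybut-3-enyl]-4-methoxy-2H-pyran-2-one F4. MnO2 in CH2Cl2 would oxidise the allylic alcohol to enone 12.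

3. Step 2. Lithiation at C6, between the dioxolane and the 5-methoxy group, may compete with lithiation at C3, and the dioxolane may fragment under the base, so that the oxygen ends up at the wrong carbon or the material is lost. The fallback sets out from aldehyde 1 and comes back at aryllithium 3; it fixes the position by phenol-directed bromination. BCl3 in CH2Cl2 at 0 °C would cleave the methoxy group ortho to the aldehyde to give 2-hydroxy-4,5-dimethoxybenzaldehyde F5. Br2 with NaOAc in AcOH should brominate C3, the only free position ortho to the phenol, to give 3-bromo-2-hydroxy-4,5-dimethoxybenzaldehyde F6. MeI and K2CO3 in DMF would give 3-bromo-2,4,5-trimethoxybenzaldehyde F7, and ethylene glycol with TsOH would give 2-(3-bromo-2,4,5-trimethoxyphenyl)-1,3-dioxolane F8. Bromine–lithium exchange with n-BuLi in THF at −78 °C then gives 3, which is borylated, oxidised and hydrolysed as in step 2.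

**Further compounds**
F1 | step 6 | 1-[2-hydroxy-4-methoxy-6-(methoxymethoxy)phenyl]ethanone | CC(=O)c1c(O)cc(OC)cc1OCOC
F2 | step 6 | (E)-3-(3-benzyloxy-2,4,5-trimethoxyphenyl)-1-[2-hydroxy-4-methoxy-6-(methoxymethoxy)phenyl]prop-2-en-1-one | COCOc1cc(OC)cc(O)c1C(=O)/C=C/c1cc(OC)c(OC)c(OCc2ccccc2)c1OC
F3 | step 5 | (E)-3-(3-benzyloxy-2,4,5-trimethoxyphenyl)prop-2-enal | O=C/C=C/c1cc(OC)c(OC)c(OCc2ccccc2)c1OC
F4 | step 5 | (±)-6-[(E)-4-(3-benzyloxy-2,4,5-trimethoxyphenyl)-2-hydroxybut-3-enyl]-4-methoxy-2H-pyran-2-one (racemic) | COc1cc(CC(O)/C=C/c2cc(OC)c(OC)c(OCc3ccccc3)c2OC)oc(=O)c1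
F5 | step 2 | 2-hydroxy-4,5-dimethoxybenzaldehyde | COc1cc(O)c(C=O)cc1OC
F6 | step 2 | 3-bromo-2-hydroxy-4,5-dimethoxybenzaldehyde | COc1cc(C=O)c(O)c(Br)c1OC
F7 | step 2 | 3-bromo-2,4,5-trimethoxybenzaldehyde | COc1cc(C=O)c(OC)c(Br)c1OC
F8 | step 2 | 2-(3-bromo-2,4,5-trimethoxyphenyl)-1,3-dioxolane | COc1cc(C2OCCO2)c(OC)c(Br)c1OC
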